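**Retrosynthetic overview**
- Target ← fluoride removal of a C3 silyl ether ← Stille coupling (C14–C15) of a ring-bearing trienyl iodide with a C6 dienylstannane alcohol.
- Trienyl iodide ← Horner–Wadsworth–Emmons olefination (C11=C12) of a C15 dihydrofuranyl enal with an iodoallyl phosphonate.
- Dihydrofuran ring (the second ring, formed late; sets C8) ← AgNO3-catalysed 5-endo cycloisomerisation of an α-hydroxyallene with axis-to-centre chirality transfer.
- Allene ← syn-SN2′ hydride opening of an alkynyl epoxide (Sonogashira enyne ester); epoxide ← Sharpless epoxidation of a cyclohexenylmethanol.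
- The cyclohexane ring (the first ring) is carried through from achiral ketoisophorone; its stereocentres come from an ene-reductase and then a ketoreductase.

Assumption: enzymes are isolated recombinant proteins with cofactor recycling; TBS = tert-butyldimethylsilyl; from step 7 on, locants such as C3, C5, C6, C8 in the Why lines are carotenoid locants (ring C1–C6, chain C7 onward).

**Step 1**
Reactants: 1 2,6,6-trimethylcyclohex-2-ene-1,4-dione (ketoisophorone)
Product: 2 (6R)-2,2,6-trimethylcyclohexane-1,4-dione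
Conditions: ene-reductase (flavin-dependent old yellow enzyme family), NADP+ (cat.), glucose dehydrogenase, D-glucose, phosphate buffer pH 7.0, 30 °C
Reagents that add atoms: none
Why: The ene-reductase adds hydride and a proton anti across the enedione C=C inside its chiral active site (biocatalytic asymmetric alkene reduction), which sets the methyl-bearing carbon as R and leaves both carbonyls untouched.

**Step 2**
Reactants: 2 (6R)-2,2,6-trimethylcyclohexane-1,4-dione
Product: 3 (4R,6R)-4-hydroxy-2,2,6-trimethylcyclohexan-1-one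
Conditions: ketoreductase (NADH-dependent carbonyl reductase of the levodione reductase type), NAD+ (cat.), glucose dehydrogenase, D-glucose, phosphate buffer pH 7.0, 30 °C; recrystallise
Reagents that add atoms: none
Why: The ketoreductase transfers hydride only to the unhindered C4 carbonyl and only to one face (enzymatic asymmetric ketone reduction), giving the 4R carbinol trans to the C6 methyl while the hindered C1 ketone stays.

**Step 3**
Reactants: 3 (4R,6R)-4-hydroxy-2,2,6-trimethylcyclohexan-1-one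
Product: 4 (4R,6R)-4-(TBSO)-2,2,6-trimethylcyclohexan-1-one
Conditions: TBSCl, imidazole, DMF, rt
Reagents that add atoms: tert-butyldimethylsilyl chloride, CC(C)(C)[Si](C)(C)Cl
Why: Silyl ether formation masks the secondary alcohol for the enolate, hydride and organometallic steps that follow.

**Step 4**
Reactants: 4 (4R,6R)-4-(TBSO)-2,2,6-trimethylcyclohexan-1-one
Product: 6 (4R)-4-(TBSO)-2,6,6-trimethylcyclohex-1-en-1-yl trifluoromethanesulfonate, via lithium enolate 5 (not isolated)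
Conditions: LiN(i-Pr)2, THF, −78 °C; then PhNTf2, −78 → 0 °C
Reagents that add atoms: N-phenylbis(trifluoromethanesulfonimide), FC(F)(F)S(=O)(=O)N(c1ccccc1)S(=O)(=O)C(F)(F)F
Why: The ketone can enolise only toward C6 because C2 is quaternary, so deprotonation and O-triflation (enol triflate formation) give one regioisomer; the C6 centre is deliberately erased here after serving as the recognition element in step 2, and the C4 carbinol centre is untouched.

**Step 5**
Reactants: 6 (4R)-4-(TBSO)-2,6,6-trimethylcyclohex-1-en-1-yl trifluoromethanesulfonate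
Product: 7 methyl (4R)-4-(TBSO)-2,6,6-trimethylcyclohex-1-ene-1-carboxylate
Conditions: Pd(OAc)2 (cat.), PPh3, CO (1 atm), MeOH, Et3N, DMF, 60 °C
Reagents that add atoms: carbon monoxide, [C-]#[O+]; methanol, CO
Why: Pd(OAc)2/PPh3-catalysed methoxycarbonylation of the vinyl triflate (oxidative addition, CO insertion, methanolysis) installs C7 at the ester oxidation level.

**Step 6**
Reactants: 7 methyl (4R)-4-(TBSO)-2,6,6-trimethylcyclohex-1-ene-1-carboxylate
Product: 8 [(4R)-4-(TBSO)-2,6,6-trimethylcyclohex-1-en-1-yl]methanol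
Conditions: i-Bu2AlH, CH2Cl2, −78 °C; aq. KNaC4H4O6
Reagents that add atoms: none
Why: i-Bu2AlH reduces the hindered enoate in 1,2-fashion (ester reduction) to the primary allylic alcohol that will direct the epoxidation.

**Step 7**
Reactants: 8 [(4R)-4-(TBSO)-2,6,6-trimethylcyclohex-1-en-1-yl]methanol
Product: 9 [(1R,4S,6R)-4-(TBSO)-2,2,6-trimethyl-7-oxabicyclo[4.1.0]heptan-1-yl]methanol
Conditions: Ti(OiPr)4 (0.2 equiv), D-(−)-diethyl tartrate (0.25 equiv), t-BuOOH, 4 Å MS, CH2Cl2, −20 °C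
Reagents that add atoms: tert-butyl hydroperoxide, CC(C)(C)OO
Why: Sharpless asymmetric epoxidation of the primary allylic alcohol with the D-tartrate ligand delivers oxygen to the ring face anti to the C3 silyloxy group, so the C5 (R) and C6 epoxide centres are set under catalyst control.

**Step 8**
Reactants: 9 [(1R,4S,6R)-4-(TBSO)-2,2,6-trimethyl-7-oxabicyclo[4.1.0]heptan-1-yl]methanol
Product: 10 (1S,4S,6R)-4-(TBSO)-2,2,6-trimethyl-7-oxabicyclo[4.1.0]heptane-1-carbaldehyde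
Conditions: Dess–Martin periodinane, pyridine, CH2Cl2, 0 °C → rt
Reagents that add atoms: none
Why: Buffered Dess–Martin oxidation gives the aldehyde without opening the epoxide, and the product cannot epimerise because its α-carbon is quaternary.

**Step 9**
Reactants: 10 (1S,4S,6R)-4-(TBSO)-2,2,6-trimethyl-7-oxabicyclo[4.1.0]heptane-1-carbaldehyde
Product: 11 (1R,4S,6R)-4-(TBSO)-1-ethynyl-2,2,6-trimethyl-7-oxabicyclo[4.1.0]heptane
Conditions: dimethyl (1-diazo-2-oxopropyl)phosphonate, K2CO3, MeOH, 0 °C → rt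
Reagents that add atoms: dimethyl (1-diazo-2-oxopropyl)phosphonate, COP(=O)(OC)C(=[N+]=[N-])C(C)=O
Why: Seyferth–Gilbert homologation with the Ohira–Bestmann reagent turns the non-enolisable aldehyde into the terminal alkyne (adding C8) under mild carbonate conditions that spare the epoxide and the silyl ether.

**Step 10**
Reactants: 12 ethyl 3-oxobutanoate
Product: 13 ethyl (2E)-3-{[(trifluoromethyl)sulfonyl]oxy}but-2-enoate
Conditions: Tf2O, aq. Me4NOH, hexane, 5–10 °C
Reagents that add atoms: trifluoromethanesulfonic anhydride, FC(F)(F)S(=O)(=O)OS(=O)(=O)C(F)(F)F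
Why: O-triflation of the acetoacetate enolate with the non-chelating tetramethylammonium counter-ion goes through the extended enolate and gives the (E)-enol triflate (stereoselective enol triflate formation), which fixes the future C9=C10 geometry.

**Step 11**
Reactants: 11 (1R,4S,6R)-4-(TBSO)-1-ethynyl-2,2,6-trimethyl-7-oxabicyclo[4.1.0]heptane; 13 ethyl (2E)-3-{[(trifluoromethyl)sulfonyl]oxy}but-2-enoate
Product: 14 ethyl (2E)-5-[(1R,4S,6R)-4-(TBSO)-2,2,6-trimethyl-7-oxabicyclo[4.1.0]heptan-1-yl]-3-methylpent-2-en-4-ynoate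
Conditions: PdCl2(PPh3)2 (cat.), CuI (cat.), Et3N, THF, rt
Reagents that add atoms: none
Why: Sonogashira coupling of the terminal alkyne with the activated β-triflyloxy enoate proceeds at room temperature with retention of alkene geometry, giving the 9E enyne without disturbing the hindered propargylic epoxide.

**Step 12**
Reactants: 14 ethyl (2E)-5-[(1R,4S,6R)-4-(TBSO)-2,2,6-trimethyl-7-oxabicyclo[4.1.0]heptan-1-yl]-3-methylpent-2-en-4-ynoate
Product: 16 (2E)-5-[(2R,4S)-4-(TBSO)-2-hydroxy-2,6,6-trimethylcyclohexylidene]-3-methylpenta-2,4-dien-1-ol (R allene axis; 3S,5R,6R in carotenoid locants), via epoxy enynol aluminium alkoxide 15 (not isolated)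
Conditions: i-Bu2AlH (5 equiv), CH2Cl2, −78 → 0 °C; aq. KNaC4H4O6
Reagents that add atoms: none
Why: i-Bu2AlH first reduces the ester and then, bound to the epoxide oxygen, delivers hydride to C8 on the face of the departing C6–O bond (syn-SN2′ reduction of a propargylic epoxide), which gives the allene with the R axis and frees the C5 tertiary alcohol with its configuration unchanged.

**Step 13**
Reactants: 16 (2E)-5-[(2R,4S)-4-(TBSO)-2-hydroxy-2,6,6-trimethylcyclohexylidene]-3-methylpenta-2,4-dien-1-ol (R allene axis)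
Product: 17 (2E)-3-[(2S,6S,7aR)-6-(TBSO)-4,4,7a-trimethyl-2,4,5,6,7,7a-hexahydro-1-benzofuran-2-yl]but-2-en-1-ol
Conditions: AgNO3 (0.2 equiv), CaCO3, acetone/H2O, rt, dark
Reagents that add atoms: none
Why: AgNO3 activates the allene as a π-acid and the C5 hydroxyl adds to C8 in a 5-endo cycloisomerisation (α-hydroxyallene to 2,5-dihydrofuran) whose geometry converts the R axis into the 8S centre (C8 side chain cis to the C5 methyl), while CaCO3 keeps the doubly allylic ether from ionising.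

**Step 14**
Reactants: 17 (2E)-3-[(2S,6S,7aR)-6-(TBSO)-4,4,7a-trimethyl-2,4,5,6,7,7a-hexahydro-1-benzofuran-2-yl]but-2-en-1-ol
Product: 18 (2E)-3-[(2S,6S,7aR)-6-(TBSO)-4,4,7a-trimethyl-2,4,5,6,7,7a-hexahydro-1-benzofuran-2-yl]but-2-enal
Conditions: MnO2, CH2Cl2, rt
Reagents that add atoms: none
Why: MnO2 oxidises the primary allylic alcohol to the enal under neutral heterogeneous conditions (allylic oxidation) that touch neither the silyl ether nor the acid-labile C8–O bond.

**Step 15**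
Reactants: 19 prop-2-yn-1-ol
Product: 21 (2E)-3-iodo-2-methylprop-2-en-1-ol, via vinylalane 20 (not isolated)
Conditions: AlMe3, Cp2ZrCl2 (0.25 equiv), CH2Cl2, 0 °C → rt; then I2, THF, −30 → 0 °C
Reagents that add atoms: trimethylaluminium, C[Al](C)C; iodine, II
Why: Cp2ZrCl2-catalysed Negishi carboalumination adds methyl and aluminium syn across the alkyne with aluminium at the terminus, and iodinolysis with retention gives the (E)-iodoalkene that becomes C13=C14.

**Step 16**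
Reactants: 21 (2E)-3-iodo-2-methylprop-2-en-1-ol
Product: 22 (1E)-3-bromo-1-iodo-2-methylprop-1-ene
Conditions: CBr4, PPh3, CH2Cl2, 0 °C
Reagents that add atoms: tetrabromomethane, BrC(Br)(Br)Br
Why: Appel bromination converts the allylic alcohol into the bromide under neutral conditions without affecting the vinyl iodide or the alkene geometry.

**Step 17**
Reactants: 22 (1E)-3-bromo-1-iodo-2-methylprop-1-ene
Product: 23 diethyl [(2E)-3-iodo-2-methylprop-2-en-1-yl]phosphonate
Conditions: P(OEt)3, neat, 100 °C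
Reagents that add atoms: triethyl phosphite, CCOP(OCC)OCC
Why: Michaelis–Arbuzov reaction of the allylic bromide gives the phosphonate, the vinyl iodide being inert to the phosphite in the absence of a metal catalyst.

**Step 18**
Reactants: 23 diethyl [(2E)-3-iodo-2-methylprop-2-en-1-yl]phosphonate; 18 (2E)-3-[(2S,6S,7aR)-6-(TBSO)-4,4,7a-trimethyl-2,4,5,6,7,7a-hexahydro-1-benzofuran-2-yl]but-2-enal
Product: 25 (2S,6S,7aR)-6-(TBSO)-2-[(2E,4E,6E)-7-iodo-6-methylhepta-2,4,6-trien-2-yl]-4,4,7a-trimethyl-2,4,5,6,7,7a-hexahydro-1-benzofuran, via sodium phosphonate carbanion 24 (not isolated)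
Conditions: 23, NaN(SiMe3)2, THF, −78 °C; then 18, −78 → 0 °C
Reagents that add atoms: none
Why: Horner–Wadsworth–Emmons olefination of the enal with the allylic phosphonate carbanion forms C11=C12 with E selectivity at low temperature, where carbonyl addition outruns deprotonation at C8, so the 8S centre and the 13E iodoalkene are retained.

**Step 19**
Reactants: 26 (2E)-3-(tributylstannyl)prop-2-en-1-ol
Product: 27 (2E)-3-(tributylstannyl)prop-2-enal
Conditions: MnO2, CH2Cl2, rt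
Reagents that add atoms: none
Why: MnO2 oxidises the allylic alcohol to the enal (allylic oxidation) without protodestannylation.

**Step 20**
Reactants: 27 (2E)-3-(tributylstannyl)prop-2-enal; 28 ethyl 2-(triphenylphosphoranylidene)propanoate
Product: 29 ethyl (2E,4E)-2-methyl-5-(tributylstannyl)penta-2,4-dienoate
Conditions: CH2Cl2, rt
Reagents that add atoms: none
Why: Wittig olefination with the stabilised ylide gives the (E)-trisubstituted enoate (future C14′=C13′) and leaves the (E)-vinylstannane untouched.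

**Step 21**
Reactants: 29 ethyl (2E,4E)-2-methyl-5-(tributylstannyl)penta-2,4-dienoate
Product: 30 (2E,4E)-2-methyl-5-(tributylstannyl)penta-2,4-dien-1-ol
Conditions: i-Bu2AlH, CH2Cl2, −78 °C; aq. KNaC4H4O6
Reagents that add atoms: none
Why: i-Bu2AlH reduces the dienoate in 1,2-fashion to the allylic alcohol (ester reduction) and tolerates the vinylstannane at low temperature.

**Step 22**
Reactants: 25 (2S,6S,7aR)-6-(TBSO)-2-[(2E,4E,6E)-7-iodo-6-methylhepta-2,4,6-trien-2-yl]-4,4,7a-trimethyl-2,4,5,6,7,7a-hexahydro-1-benzofuran; 30 (2E,4E)-2-methyl-5-(tributylstannyl)penta-2,4-dien-1-ol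
Product: 31 (2E,4E,6E,8E,10E)-11-[(2S,6S,7aR)-6-(TBSO)-4,4,7a-trimethyl-2,4,5,6,7,7a-hexahydro-1-benzofuran-2-yl]-2,7-dimethyldodeca-2,4,6,8,10-pentaen-1-ol
Conditions: Pd2(dba)3·CHCl3 (cat.), AsPh3, NMP, rt, dark
Reagents that add atoms: none
Why: Stille cross-coupling joins C14 and C15 with retention of both alkene geometries under neutral conditions compatible with the free alcohol, the silyl ether and the doubly allylic C8 ether.

**Step 23**
Reactants: 31 (2E,4E,6E,8E,10E)-11-[(2S,6S,7aR)-6-(TBSO)-4,4,7a-trimethyl-2,4,5,6,7,7a-hexahydro-1-benzofuran-2-yl]-2,7-dimethyldodeca-2,4,6,8,10-pentaen-1-ol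
Product: 32 (2E,4E,6E,8E,10E)-11-[(2S,6S,7aR)-6-hydroxy-4,4,7a-trimethyl-2,4,5,6,7,7a-hexahydro-1-benzofuran-2-yl]-2,7-dimethyldodeca-2,4,6,8,10-pentaen-1-ol
Conditions: Bu4NF, THF, 0 °C → rt
Reagents that add atoms: none
Why: Fluoride cleaves the silyl ether (desilylation) under non-acidic conditions, so the acid-labile 8S furanoid centre and the all-E polyene survive and the target is released.

**Compound list**
1 | 2,6,6-trimethylcyclohex-2-ene-1,4-dione (ketoisophorone) | CC1=CC(=O)CC(C)(C)C1=O | starting material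
2 | (6R)-2,2,6-trimethylcyclohexane-1,4-dione | C[C@@H]1CC(=O)CC(C)(C)C1=O | intermediate
3 | (4R,6R)-4-hydroxy-2,2,6-trimethylcyclohexan-1-one | C[C@@H]1C[C@@H](O)CC(C)(C)C1=O | intermediate
4 | (4R,6R)-4-(tert-butyldimethylsilyloxy)-2,2,6-trimethylcyclohexan-1-one | C[C@@H]1C[C@@H](O[Si](C)(C)C(C)(C)C)CC(C)(C)C1=O | intermediate
5 | lithium (4R)-4-(TBSO)-2,6,6-trimethylcyclohex-1-en-1-olate | [Li+].CC1=C([O-])C(C)(C)C[C@H](O[Si](C)(C)C(C)(C)C)C1 | intermediate (not isolated)
6 | (4R)-4-(TBSO)-2,6,6-trimethylcyclohex-1-en-1-yl trifluoromethanesulfonate | CC1=C(OS(=O)(=O)C(F)(F)F)C(C)(C)C[C@H](O[Si](C)(C)C(C)(C)C)C1 | intermediate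
7 | methyl (4R)-4-(TBSO)-2,6,6-trimethylcyclohex-1-ene-1-carboxylate | CC1=C(C(=O)OC)C(C)(C)C[C@H](O[Si](C)(C)C(C)(C)C)C1 | intermediate
8 | [(4R)-4-(TBSO)-2,6,6-trimethylcyclohex-1-en-1-yl]methanol | CC1=C(CO)C(C)(C)C[C@H](O[Si](C)(C)C(C)(C)C)C1 | intermediate
9 | [(1R,4S,6R)-4-(TBSO)-2,2,6-trimethyl-7-oxabicyclo[4.1.0]heptan-1-yl]methanol (epoxide anti to the silyloxy group) | C[C@@]12C[C@@H](O[Si](C)(C)C(C)(C)C)CC(C)(C)[C@]1(CO)O2 | intermediate
10 | (1S,4S,6R)-4-(TBSO)-2,2,6-trimethyl-7-oxabicyclo[4.1.0]heptane-1-carbaldehyde | C[C@@]12C[C@@H](O[Si](C)(C)C(C)(C)C)CC(C)(C)[C@]1(C=O)O2 | intermediate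
11 | (1R,4S,6R)-4-(TBSO)-1-ethynyl-2,2,6-trimethyl-7-oxabicyclo[4.1.0]heptane | C[C@@]12C[C@@H](O[Si](C)(C)C(C)(C)C)CC(C)(C)[C@]1(C#C)O2 | intermediate
12 | ethyl 3-oxobutanoate | CCOC(=O)CC(C)=O | starting material
13 | ethyl (2E)-3-{[(trifluoromethyl)sulfonyl]oxy}but-2-enoate | CCOC(=O)/C=C(\C)OS(=O)(=O)C(F)(F)F | intermediate
14 | ethyl (2E)-5-[(1R,4S,6R)-4-(TBSO)-2,2,6-trimethyl-7-oxabicyclo[4.1.0]heptan-1-yl]-3-methylpent-2-en-4-ynoate | C[C@@]12C[C@@H](O[Si](C)(C)C(C)(C)C)CC(C)(C)[C@]1(C#C/C(C)=C/C(=O)OCC)O2 | intermediate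
15 | diisobutylaluminium (2E)-5-[(1R,4S,6R)-4-(TBSO)-2,2,6-trimethyl-7-oxabicyclo[4.1.0]heptan-1-yl]-3-methylpent-2-en-4-yn-1-olate | C[C@@]12C[C@@H](O[Si](C)(C)C(C)(C)C)CC(C)(C)[C@]1(C#C/C(C)=C/CO[Al](CC(C)C)CC(C)C)O2 | intermediate (not isolated)
16 | (2E)-5-[(2R,4S)-4-(TBSO)-2-hydroxy-2,6,6-trimethylcyclohexylidene]-3-methylpenta-2,4-dien-1-ol, R allene axis (3S,5R,6R in carotenoid locants) | OC/C=C(C)/C=[C@@]=C1C(C)(C)C[C@H](O[Si](C)(C)C(C)(C)C)C[C@@]1(C)O | intermediate
17 | (2E)-3-[(2S,6S,7aR)-6-(TBSO)-4,4,7a-trimethyl-2,4,5,6,7,7a-hexahydro-1-benzofuran-2-yl]but-2-en-1-ol | OC/C=C(C)/[C@@H]1C=C2C(C)(C)C[C@H](O[Si](C)(C)C(C)(C)C)C[C@@]2(C)O1 | intermediate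
18 | (2E)-3-[(2S,6S,7aR)-6-(TBSO)-4,4,7a-trimethyl-2,4,5,6,7,7a-hexahydro-1-benzofuran-2-yl]but-2-enal | O=C/C=C(C)/[C@@H]1C=C2C(C)(C)C[C@H](O[Si](C)(C)C(C)(C)C)C[C@@]2(C)O1 | intermediate
19 | prop-2-yn-1-ol | C#CCO | starting material
20 | dimethylaluminium (2E)-3-(dimethylalumanyl)-2-methylprop-2-en-1-olate | C[Al](C)OC/C(C)=C/[Al](C)C | intermediate (not isolated)
21 | (2E)-3-iodo-2-methylprop-2-en-1-ol | OC/C(C)=C/I | intermediate
22 | (1E)-3-bromo-1-iodo-2-methylprop-1-ene | BrC/C(C)=C/I | intermediate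
23 | diethyl [(2E)-3-iodo-2-methylprop-2-en-1-yl]phosphonate | CCOP(=O)(OCC)C/C(C)=C/I | intermediate
24 | sodium (2E)-1-(diethoxyphosphoryl)-3-iodo-2-methylprop-2-en-1-ide | [Na+].CCOP(=O)(OCC)[CH-]/C(C)=C/I | intermediate (not isolated)
25 | (2S,6S,7aR)-6-(TBSO)-2-[(2E,4E,6E)-7-iodo-6-methylhepta-2,4,6-trien-2-yl]-4,4,7a-trimethyl-2,4,5,6,7,7a-hexahydro-1-benzofuran | I/C=C(C)/C=C/C=C(C)/[C@@H]1C=C2C(C)(C)C[C@H](O[Si](C)(C)C(C)(C)C)C[C@@]2(C)O1 | intermediate
26 | (2E)-3-(tributylstannyl)prop-2-en-1-ol | CCCC[Sn](CCCC)(CCCC)/C=C/CO | starting material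
27 | (2E)-3-(tributylstannyl)prop-2-enal | CCCC[Sn](CCCC)(CCCC)/C=C/C=O | intermediate
28 | ethyl 2-(triphenylphosphoranylidene)propanoate | CCOC(=O)C(C)=P(c1ccccc1)(c1ccccc1)c1ccccc1 | starting material
29 | ethyl (2E,4E)-2-methyl-5-(tributylstannyl)penta-2,4-dienoate | CCCC[Sn](CCCC)(CCCC)/C=C/C=C(\C)C(=O)OCC | intermediate
30 | (2E,4E)-2-methyl-5-(tributylstannyl)penta-2,4-dien-1-ol | CCCC[Sn](CCCC)(CCCC)/C=C/C=C(\C)CO | intermediate
31 | (2E,4E,6E,8E,10E)-11-[(2S,6S,7aR)-6-(TBSO)-4,4,7a-trimethyl-2,4,5,6,7,7a-hexahydro-1-benzofuran-2-yl]-2,7-dimethyldodeca-2,4,6,8,10-pentaen-1-ol | CC(/C=C/C=C(\C)[C@@H]1C=C2C(C)(C)C[C@H](O[Si](C)(C)C(C)(C)C)C[C@@]2(C)O1)=C\C=C\C=C(/C)CO | intermediate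
32 | (2E,4E,6E,8E,10E)-11-[(2S,6S,7aR)-6-hydroxy-4,4,7a-trimethyl-2,4,5,6,7,7a-hexahydro-1-benzofuran-2-yl]-2,7-dimethyldodeca-2,4,6,8,10-pentaen-1-ol | CC(/C=C/C=C(\C)[C@@H]1C=C2C(C)(C)C[C@H](O)C[C@@]2(C)O1)=C\C=C\C=C(/C)CO | target

**Totals and risks**
Total step count: 23. Longest linear sequence: 16 steps (steps 1–9, 11–14, 18, 22, 23).

Step 12 is risky because the reduction must give a single allene epimer; if the S axis or direct epoxide reduction competes, control of C8 is lost. The fallback sets out from epoxy aldehyde 10 and avoids the allene altogether. A Horner–Wadsworth–Emmons reaction with commercial triethyl 3-methyl-4-phosphonocrotonate (NaH, THF, 0 °C) gives ethyl (2E,4E)-5-[(1S,4S,6R)-4-(TBSO)-2,2,6-trimethyl-7-oxabicyclo[4.1.0]heptan-1-yl]-3-methylpenta-2,4-dienoate F1. Reduction with i-Bu2AlH gives (2E,4E)-5-[(1S,4S,6R)-4-(TBSO)-2,2,6-trimethyl-7-oxabicyclo[4.1.0]heptan-1-yl]-3-methylpenta-2,4-dien-1-ol F2. The classical acid-catalysed 5,6-epoxide to 5,8-furanoid rearrangement (catalytic pyridinium p-toluenesulfonate, CH2Cl2, 0 °C) then gives 17 together with its C8 epimer (2E)-3-[(2R,6S,7aR)-6-(TBSO)-4,4,7a-trimethyl-2,4,5,6,7,7a-hexahydro-1-benzofuran-2-yl]but-2-en-1-ol F3, which is removed by preparative HPLC. The route is rejoined at 17, at the price of stereocontrol at C8 (about half the material).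

Step 13 is risky because the cycloisomerisation has not been tested on this vinylallene and the product is an acid-labile doubly allylic ether. The fallback sets out from allenic diol 16 and closes the ring with an electrophile instead of a π-acid. N-iodosuccinimide with NaHCO3 in CH2Cl2 at 0 °C gives, by iodoetherification with the same axis-to-centre transfer, (2E)-3-[(2R,6S,7aR)-6-(TBSO)-3-iodo-4,4,7a-trimethyl-2,4,5,6,7,7a-hexahydro-1-benzofuran-2-yl]but-2-en-1-ol F4. Hydrodeiodination with Bu3SnH and catalytic Pd(PPh3)4 in THF returns to the route at 17.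

Step 18 is risky because the carbanion of 23 is a strong base meeting an enal that can epimerise at C8, and it carries a vinyl iodide. The fallback sets out from alcohol 17 and reverses the polarity. A Mitsunobu reaction with 1-phenyl-1H-tetrazole-5-thiol (PPh3, DIAD, THF) gives 5-({(2E)-3-[(2S,6S,7aR)-6-(TBSO)-4,4,7a-trimethyl-2,4,5,6,7,7a-hexahydro-1-benzofuran-2-yl]but-2-en-1-yl}sulfanyl)-1-phenyl-1H-tetrazole F5. Oxidation with H2O2 and catalytic (NH4)6Mo7O24·4H2O in EtOH gives the corresponding sulfone 5-({(2E)-3-[(2S,6S,7aR)-6-(TBSO)-4,4,7a-trimethyl-2,4,5,6,7,7a-hexahydro-1-benzofuran-2-yl]but-2-en-1-yl}sulfonyl)-1-phenyl-1H-tetrazole F6. Julia–Kocienski olefination (KN(SiMe3)2, THF, −78 °C) with an excess of commercial (2E,4E,6E)-2,7-dimethylocta-2,4,6-trienedial forms C11=C12 and gives (2E,4E,6E,8E,10E)-11-[(2S,6S,7aR)-6-(TBSO)-4,4,7a-trimethyl-2,4,5,6,7,7a-hexahydro-1-benzofuran-2-yl]-2,7-dimethyldodeca-2,4,6,8,10-pentaenal F7, any 11Z isomer being separated by chromatography. NaBH4 in MeOH at 0 °C reduces it to 31, where the route is rejoined.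

**Further compounds**
F1 | step 12 | ethyl (2E,4E)-5-[(1S,4S,6R)-4-(TBSO)-2,2,6-trimethyl-7-oxabicyclo[4.1.0]heptan-1-yl]-3-methylpenta-2,4-dienoate | C[C@@]12C[C@@H](O[Si](C)(C)C(C)(C)C)CC(C)(C)[C@]1(/C=C/C(C)=C/C(=O)OCC)O2
F2 | step 12 | (2E,4E)-5-[(1S,4S,6R)-4-(TBSO)-2,2,6-trimethyl-7-oxabicyclo[4.1.0]heptan-1-yl]-3-methylpenta-2,4-dien-1-ol | C[C@@]12C[C@@H](O[Si](C)(C)C(C)(C)C)CC(C)(C)[C@]1(/C=C/C(C)=C/CO)O2
F3 | step 12 | (2E)-3-[(2R,6S,7aR)-6-(TBSO)-4,4,7a-trimethyl-2,4,5,6,7,7a-hexahydro-1-benzofuran-2-yl]but-2-en-1-ol | OC/C=C(C)/[C@H]1C=C2C(C)(C)C[C@H](O[Si](C)(C)C(C)(C)C)C[C@@]2(C)O1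
F4 | step 13 | (2E)-3-[(2R,6S,7aR)-6-(TBSO)-3-iodo-4,4,7a-trimethyl-2,4,5,6,7,7a-hexahydro-1-benzofuran-2-yl]but-2-en-1-ol | OC/C=C(C)/[C@@H]1C(I)=C2C(C)(C)C[C@H](O[Si](C)(C)C(C)(C)C)C[C@@]2(C)O1
F5 | step 18 | 5-({(2E)-3-[(2S,6S,7aR)-6-(TBSO)-4,4,7a-trimethyl-2,4,5,6,7,7a-hexahydro-1-benzofuran-2-yl]but-2-en-1-yl}sulfanyl)-1-phenyl-1H-tetrazole | c1ccccc1-n1nnnc1SC/C=C(C)/[C@@H]1C=C2C(C)(C)C[C@H](O[Si](C)(C)C(C)(C)C)C[C@@]2(C)O1
F6 | step 18 | 5-({(2E)-3-[(2S,6S,7aR)-6-(TBSO)-4,4,7a-trimethyl-2,4,5,6,7,7a-hexahydro-1-benzofuran-2-yl]but-2-en-1-yl}sulfonyl)-1-phenyl-1H-tetrazole | c1ccccc1-n1nnnc1S(=O)(=O)C/C=C(C)/[C@@H]1C=C2C(C)(C)C[C@H](O[Si](C)(C)C(C)(C)C)C[C@@]2(C)O1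
F7 | step 18 | (2E,4E,6E,8E,10E)-11-[(2S,6S,7aR)-6-(TBSO)-4,4,7a-trimethyl-2,4,5,6,7,7a-hexahydro-1-benzofuran-2-yl]-2,7-dimethyldodeca-2,4,6,8,10-pentaenal | CC(/C=C/C=C(\C)[C@@H]1C=C2C(C)(C)C[C@H](O[Si](C)(C)C(C)(C)C)C[C@@]2(C)O1)=C\C=C\C=C(/C)C=O
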